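## Structural features

CNP0271389.1 is a 3,8''-linked biflavonoid. A 5,7,4'-trihydroxyflavanone (rings A, C and B, the naringenin unit) is joined through C3 to C8'' of a 5'',7'',4'''-trihydroxyflavone (the apigenin unit), and O7'', the oxygen ortho to the interflavonoid bond, is a sulfate monoester. Ring C holds the only two stereocentres, C2 (R) and C3 (S); they are adjacent and 2,3-trans, with both aryl groups equatorial. C3–H is both α to the C4 ketone and benzylic to the flavone, so it epimerises easily. The O1–C2 bond can open by E1cB (retro-oxa-Michael) or, once the 4'-hydroxyl is free, through a para-quinone methide, so any base used late threatens both centres. The aryl sulfate is polar and acid-labile and must be placed on one of six phenols. The C3–C8'' bond is flanked by O7'' and O1'' on one side and by C4=O and C2 on the other; this crowded bond, the two stereocentres and the site of sulfation are the real difficulties. The key step exploits the fact that O1–C2 is a benzylic ether para to the 4'-hydroxyl of ring B: C2 is the exocyclic carbon of a para-quinone methide of ring B, and the ring A oxygen that becomes O1 is the nucleophile.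

## Logic of the disconnections

**20 ⇒ 18 ⇒ 17.** The four O–CH2Ph bonds and the O–CH2 bond of a neopentyl sulfate diester are cut. The sulfate is carried as a neutral diester from the start instead of being installed at the end. This removes any need to re-protect the 4'-hydroxyl or to sulfate a hindered phenol on a base-sensitive flavanone, and every intermediate up to 17 is neutral and chromatographable. The forward steps must dealkylate at the neopentyl carbon without epimerising C2 or C3, and must hydrogenolyse the benzyl ethers without touching the benzylic O1–C2 bond or the flavone double bond.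

**17 ⇒ 15 (through 16).** The O1–C2 bond is cut. This removes ring C and the C2 stereocentre and leaves an open-chain ketone with one stereocentre and two free phenols. The forward step must oxidise only the ring B phenol, close trans to the C3 substituent, and outrun tautomerisation of the quinone methide. O7'' must be blocked in 15, because a free hydroxyl there could close a five-membered ring onto C2.

**15 ⇒ 14 ⇒ 13.** Two O–CH2OCH3 bonds, then the C2–H and C3–H bonds, are cut. The ring A and ring B phenols must stay masked until after the reduction, because a free ring A hydroxyl would add to the enone and give racemic flavanone. Acetals are chosen so that one acidic step frees both phenols while the benzyl ethers and the sulfate diester stay. The stereocentre then comes from a prochiral enone. The forward reduction must discriminate the faces of a crowded trisubstituted enone without hydrogenolysis or epimerisation.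

**13 ⇒ 10 + 12.** The C2=C3 double bond is cut. This separates ring B as a simple aldehyde from a deoxybenzoin with an activated methylene. The forward condensation must overcome the two ortho-disubstituted aryl groups flanking that methylene and give one alkene geometry.

**10 ⇒ 6 + 9.** The C3–C8'' bond is cut. This is the convergent join of the intact flavone and the ring A ketone, and it avoids building either heterocycle. The forward α-arylation must work on a di-ortho-substituted aryl iodide and stop at mono-arylation.

**6 ⇒ 5 ⇒ 4 ⇒ 3 ⇒ 2 ⇒ 1.** The O7''–S bond, the C8''–I bond, the O7–CH2OCH3 bond and the O5 and O4' benzyl bonds are cut. O7 is singled out through its acidity, and C8 is iodinated while O7 is an electron-donating ether. The forward steps need selective mono-alkylation of 1 at O7 and C8 over C6 iodination.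

**9 ⇒ 8 ⇒ 7 and 12 ⇒ 11.** Only O–C bonds of protecting groups are cut. The chelated hydroxyl of 7 resists benzylation and is capped separately as the acetal.

## Other disconnections considered

**Alternative 1:** The cut removes three bonds of the flavone benzo ring (ring D): C8''–C8a'', C6''–C7'' and C4a''–C8a''. In the forward step the cyclobutenone A3 is heated with the flavan-bound siloxyalkyne A2. Four-electron opening gives a vinylketene, which adds [2+2] to the ynol ether; a second four-electron opening and a six-electron closure then give the resorcinol A1 (Danheiser benzannulation).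
- In its favour: the C3–aryl bond is never forged at a crowded centre. C4 in A2 and A1 is an sp3 silyl ether, so C3 cannot enolise; on configurational safety this plan is better than the chosen one. Ring D also emerges with three differently capped oxygens, so O7'' is marked without relying on the acidity order in 1; on that point it is equal or better.
- Against it: A2 needs its own enantioselective synthesis of a 2,3-trans 3-alkynylflavan. After A1 the whole pyranone of the flavone must still be added, with acylation at C4a'' competing with C6''. C4 must then be unmasked and oxidised, which re-creates the enolisable centre anyway.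
- Comparison: the thermal pericyclic cascade is mechanistically more predictable than an electrode reaction. In step count it is clearly longer, because the chosen plan buys the flavone.

**Alternative 2:** The cut removes C4a''–C4'', C4''–C3'' and O1''–C2'', the pyranone ring of the flavone. In the forward step the aryl iodide A5 and the alkyne A6 undergo carbonylative Sonogashira coupling under PdCl2(PPh3)2; the ortho-hydroxyaryl ynone then closes through the neighbouring hydroxyl to give A4.
- In its favour: it is convergent and late. A4 has exactly one free hydroxyl, at O7'', so sulfation and hydrogenolysis finish the synthesis; this endgame is as short as the chosen one and needs no masked sulfate (equal). The resorcinol ring before iodination is symmetric, so mono-iodination raises no regiochemical question.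
- Against it: A5 already contains ring C, both stereocentres and the C3–aryl bond, so this cut leaves the real difficulties to another strategy. The amine base and heat of the carbonylation meet a base-labile 3-arylflavanone with free phenols. Five-membered (aurone) closure competes with the six-membered mode.
- Comparison: the chosen plan spends its key step on ring C, where the stereochemistry lies, and keeps the flavone intact from 1. There is no gain in steps.

**Alternative 3:** The cut removes C3–C4 and O1–C2, a [4+2] construction of ring C. In the forward step a chiral phosphoric acid converts the salicylaldehyde A8 into a 4-methoxy ortho-quinone methide ion pair, which adds the (E)-stilbene A9 to give A7.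
- In its favour: two bonds, ring C and both stereocentres are made in one catalytic step from achiral partners. The alkene geometry maps onto 2,3-trans, and there is no epimerisable open-chain ketone. On stereochemical economy it is better than the chosen plan, and it is probably shorter, since A9 is one coupling step from an 8-iodoflavone such as 4.
- Against it: A9 is a crowded, weakly polarised 1,2-diarylethene. Its reactivity toward the heterodiene is lower than that of styrenes or enol ethers. The regiochemistry depends on ring B stabilising positive charge better than the oxygenated flavonyl group. Enantioinduction without a hydrogen-bonding handle is uncertain. A7 still needs its C4 ether converted into the ketone in two operations, then acetal removal and sulfation.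
- Comparison: the endgame is equal, since ring B is benzylated in A7. The chosen plan is preferred because its stereochemistry-setting steps rest on better-precedented substrate classes.

Key step: step 13

Assumption: the hydrogen sulfate form drawn is produced by brief cold acidification of the sodium salt 19; since aryl hydrogen sulfates hydrolyse under acid catalysis, 19 is the storage form.

Abbreviation used in names: Fl = 5-(benzyloxy)-2-[4-(benzyloxy)phenyl]-7-[(neopentyloxy)sulfonyloxy]-4-oxo-4H-chromen-8-yl.

## Route

Step 1
Reactants: 1 apigenin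
Product: 2 5-hydroxy-2-(4-hydroxyphenyl)-7-(methoxymethoxy)-4H-chromen-4-one
Conditions: MOMCl (1.05 equiv), K2CO3 (1.1 equiv), DMF, 0 °C to rt
Reagents that add atoms: chloromethyl methyl ether, COCCl
Why: Williamson etherification under acidity control: O7–H, para to the pyranone carbonyl, is the most acidic hydroxyl, so one equivalent of weak base should give mainly the 7-phenoxide, while O5–H is held in the hydrogen bond to C4=O. The 4'-ether and the bis-ether are expected as minor, separable by-products.

Step 2
Reactants: 2 5-hydroxy-2-(4-hydroxyphenyl)-7-(methoxymethoxy)-4H-chromen-4-one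
Product: 3 5-(benzyloxy)-2-[4-(benzyloxy)phenyl]-7-(methoxymethoxy)-4H-chromen-4-one
Conditions: BnBr (3 equiv), K2CO3 (4 equiv), DMF, 70 °C
Reagents that add atoms: benzyl bromide, BrCc1ccccc1
Why: Williamson benzylation of both remaining phenols; excess reagent and heat are needed to alkylate the chelated O5–H, and the acetal is stable to base.

Step 3
Reactants: 3 5-(benzyloxy)-2-[4-(benzyloxy)phenyl]-7-(methoxymethoxy)-4H-chromen-4-one
Product: 4 5-(benzyloxy)-2-[4-(benzyloxy)phenyl]-8-iodo-7-(methoxymethoxy)-4H-chromen-4-one
Conditions: NIS (1.15 equiv), DMF, 50 °C, dark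
Reagents that add atoms: N-iodosuccinimide, O=C1CCC(=O)N1I
Why: Electrophilic aromatic iodination of the phloroglucinol-type ring; in 5,7-dialkoxyflavones C8 (para to O5, ortho to O7 and O1) is favoured over C6, which lies between two alkoxy groups. The neutral conditions spare the acetal.

Step 4
Reactants: 4 5-(benzyloxy)-2-[4-(benzyloxy)phenyl]-8-iodo-7-(methoxymethoxy)-4H-chromen-4-one
Product: 5 5-(benzyloxy)-2-[4-(benzyloxy)phenyl]-7-hydroxy-8-iodo-4H-chromen-4-one
Conditions: 2 M HCl, MeOH/THF (1:1), 40 °C
Reagents that add atoms: none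
Why: Acid-catalysed acetal cleavage; the aryl methoxymethyl ether of this acidic phenol cleaves under dilute acid that leaves the benzyl ethers and the aryl iodide intact.

Step 5
Reactants: 5 5-(benzyloxy)-2-[4-(benzyloxy)phenyl]-7-hydroxy-8-iodo-4H-chromen-4-one
Product: 6 5-(benzyloxy)-2-[4-(benzyloxy)phenyl]-8-iodo-4-oxo-4H-chromen-7-yl neopentyl sulfate
Conditions: NaN(SiMe3)2 (1.1 equiv), THF, −78 °C; neopentyl chlorosulfate (1.3 equiv), −78 to 0 °C
Reagents that add atoms: neopentyl chlorosulfate, CC(C)(C)COS(=O)(=O)Cl
Why: O-sulfonylation of the phenoxide with a chlorosulfate ester gives the neutral aryl neopentyl sulfate diester. The neopentyl group blocks dealkylation under ordinary conditions, and the diester should tolerate acid, weak base and hydrogenation.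

Step 6
Reactants: 7 1-(2,4,6-trihydroxyphenyl)ethan-1-one
Product: 8 1-[2,4-bis(benzyloxy)-6-hydroxyphenyl]ethan-1-one
Conditions: BnBr (2.1 equiv), K2CO3 (2.5 equiv), DMF, rt
Reagents that add atoms: benzyl bromide, BrCc1ccccc1
Why: Williamson benzylation; after the first ortho hydroxyl is benzylated, the remaining one is hydrogen-bonded to the acetyl group and stays free under mild conditions.

Step 7
Reactants: 8 1-[2,4-bis(benzyloxy)-6-hydroxyphenyl]ethan-1-one
Product: 9 1-[2,4-bis(benzyloxy)-6-(methoxymethoxy)phenyl]ethan-1-one
Conditions: NaH (1.2 equiv), DMF, 0 °C; MOMCl (1.3 equiv), 0 °C to rt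
Reagents that add atoms: chloromethyl methyl ether, COCCl
Why: Irreversible deprotonation breaks the chelate and the phenoxide is alkylated (Williamson). The acetal masks the future O1 through the basic and reductive steps and is removable by acid alone.

Step 8
Reactants: 6 5-(benzyloxy)-2-[4-(benzyloxy)phenyl]-8-iodo-4-oxo-4H-chromen-7-yl neopentyl sulfate; 9 1-[2,4-bis(benzyloxy)-6-(methoxymethoxy)phenyl]ethan-1-one (1.3 equiv)
Product: 10 1-[2,4-bis(benzyloxy)-6-(methoxymethoxy)phenyl]-2-Fl-ethan-1-one
Conditions: Pd2(dba)3 (2.5 mol %), XPhos (10 mol %), K3PO4 (2.5 equiv), toluene, 90 °C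
Reagents that add atoms: none
Why: Palladium-catalysed ketone α-arylation (Buchwald–Hartwig type): oxidative addition of zerovalent palladium into C8''–I, exchange with the potassium enolate of 9 and reductive elimination form C3–C8''. The bulky biarylphosphine supports coupling of the di-ortho-substituted iodide, and the crowded product should resist a second arylation. The weak base spares the flavone and the sulfate diester.

Step 9
Reactants: 11 4-hydroxybenzaldehyde
Product: 12 4-(methoxymethoxy)benzaldehyde
Conditions: MOMCl (1.2 equiv), K2CO3 (2 equiv), acetone, rt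
Reagents that add atoms: chloromethyl methyl ether, COCCl
Why: Williamson etherification of a simple phenol; the acetal matches the ring A protecting group so that both are removed together later.

Step 10
Reactants: 10 1-[2,4-bis(benzyloxy)-6-(methoxymethoxy)phenyl]-2-Fl-ethan-1-one; 12 4-(methoxymethoxy)benzaldehyde (1.5 equiv)
Product: 13 (E)-1-[2,4-bis(benzyloxy)-6-(methoxymethoxy)phenyl]-2-Fl-3-[4-(methoxymethoxy)phenyl]prop-2-en-1-one
Conditions: piperidine (20 mol %), AcOH (20 mol %), toluene, reflux, Dean–Stark
Reagents that add atoms: none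
Why: Knoevenagel-type aldol condensation of the doubly activated methylene of the deoxybenzoin with the aldehyde through its iminium ion, driven by removal of water. Elimination under equilibrating conditions should favour the (E) isomer, with the bulky aroyl group trans to ring B. The ring A acetal prevents oxa-Michael closure to racemic flavanone.

Step 11
Reactants: 13 (E)-1-[2,4-bis(benzyloxy)-6-(methoxymethoxy)phenyl]-2-Fl-3-[4-(methoxymethoxy)phenyl]prop-2-en-1-one
Product: 14 (R)-1-[2,4-bis(benzyloxy)-6-(methoxymethoxy)phenyl]-2-Fl-3-[4-(methoxymethoxy)phenyl]propan-1-one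
Conditions: H2 (50 bar), [Ir(cod)(tBu-PHOX)]BArF (2 mol %; BArF = B[3,5-(CF3)2C6H3]4; ligand antipode that gives R), CH2Cl2, rt
Reagents that add atoms: none
Why: Iridium-catalysed asymmetric hydrogenation of an α-substituted acyclic enone with a cationic P,N complex: H2 adds to one face of C2=C3 and creates C3. The sense of induction depends on the ligand antipode and the (E) geometry, so the antipode giving the (R)-ketone is to be chosen on a model α-aryl chalcone. The homogeneous, non-basic catalyst should leave the benzyl ethers, acetals, sulfate diester and the electron-rich flavone C2''=C3'' bond alone and should not epimerise the new centre.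

Step 12
Reactants: 14 (R)-1-[2,4-bis(benzyloxy)-6-(methoxymethoxy)phenyl]-2-Fl-3-[4-(methoxymethoxy)phenyl]propan-1-one
Product: 15 (R)-1-[2,4-bis(benzyloxy)-6-hydroxyphenyl]-2-Fl-3-(4-hydroxyphenyl)propan-1-one
Conditions: 2 M HCl, MeOH/THF (1:1), 35 °C
Reagents that add atoms: none
Why: Acid-catalysed acetal cleavage frees the ring A hydroxyl and the ring B hydroxyl in one operation. Benzyl ethers and the neopentyl sulfate diester are stable to dilute acid, and acid is used instead of base or fluoride because the α-aryl ketone centre enolises much more slowly under it.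

Step 13
Reactants: 15 (R)-1-[2,4-bis(benzyloxy)-6-hydroxyphenyl]-2-Fl-3-(4-hydroxyphenyl)propan-1-one
Product: 17 (2R,3S)-5,7-bis(benzyloxy)-2-(4-hydroxyphenyl)-3-Fl-chroman-4-one, via para-quinone methide 16 (not isolated)
Conditions: graphite anode, Pt cathode, undivided cell, potential held at the first anodic wave, about 2.1 F/mol, nBu4NBF4 (0.1 M), CH2Cl2/HFIP (4:1), 2,6-lutidine (1 equiv), 0 °C
Reagents that add atoms: none
Why: The free, non-chelated 4-alkylphenol of ring B is the most easily oxidised site; loss of two electrons, the phenolic proton and the benzylic C2 proton gives the para-quinone methide 16, whose exocyclic carbon C2 is the electrophile. The closest known reaction type is the anodic (or Ag2O- or DDQ-mediated) conversion of 4-alkylphenols into para-quinone methides that are trapped by oxygen nucleophiles, as in oxidative flavan-type cyclisations. The ring A hydroxyl then adds to C2 in an intramolecular oxa-1,6-conjugate addition that restores the aromaticity of ring B, forms O1–C2 and closes ring C; because the C2=C1' double bond lies outside the new ring, this is a 6-exo-trig closure, not the 6-endo mode of a chalcone cyclisation. The new C2 centre is controlled by the existing C3 centre: in the chair-like transition state the flavonyl group at C3 and the aryl group at C2 both sit pseudo-equatorial, which leads to the 2,3-trans (2R,3S) flavanone; C3 is untouched and its descriptor changes from R to S only because O1 raises the priority of C2. Chemoselectivity for ring B is secured by the substrate: the ring A phenol is acyl-deactivated and tied into a hydrogen bond with C4=O, every other oxygen is capped as a benzyl ether or the sulfate diester, and the potential and charge are limited so that the flavone and the product are not oxidised further. Tautomerisation of 16 to the achiral α-aryl chalcone, which would erase C3, is countered by low temperature, the absence of any base stronger than 2,6-lutidine and the speed of the six-membered intramolecular capture in the cation-stabilising HFIP medium. O7'' cannot compete as a nucleophile, although a five-membered closure onto C2 would otherwise be possible, because it is held as the sulfate diester.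

Step 14
Reactants: 17 (2R,3S)-5,7-bis(benzyloxy)-2-(4-hydroxyphenyl)-3-Fl-chroman-4-one
Product: 18 sodium 5-(benzyloxy)-2-[4-(benzyloxy)phenyl]-8-[(2R,3S)-5,7-bis(benzyloxy)-2-(4-hydroxyphenyl)-4-oxochroman-3-yl]-4-oxo-4H-chromen-7-yl sulfate
Conditions: NaN3 (3 equiv), DMF, 60 °C
Reagents that add atoms: sodium azide, [Na+].[N-]=[N+]=[N-] (supplies the sodium counter-ion)
Why: SN2 dealkylation of the sulfate diester: azide attacks the neopentyl CH2 and the aryl sulfate monoanion, an excellent leaving group, departs. Azide is only weakly basic, so the 4'-phenol stays protonated and neither retro-oxa-1,6 opening nor enolisation at C3 is expected at this temperature.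

Step 15
Reactants: 18 sodium 5-(benzyloxy)-2-[4-(benzyloxy)phenyl]-8-[(2R,3S)-5,7-bis(benzyloxy)-2-(4-hydroxyphenyl)-4-oxochroman-3-yl]-4-oxo-4H-chromen-7-yl sulfate
Product: 20 (2R,3S)-5,7-dihydroxy-2-(4-hydroxyphenyl)-3-[5-hydroxy-2-(4-hydroxyphenyl)-4-oxo-7-(sulfooxy)-4H-chromen-8-yl]chroman-4-one (CNP0271389.1), via sodium salt of the debenzylated sulfate 19 (not isolated)
Conditions: H2 (1 atm), Pd/C (10 %), THF/MeOH (1:1), rt; filter; 0.1 M HCl to pH 2 at 0 °C, C18 solid-phase extraction, lyophilisation
Reagents that add atoms: none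
Why: Heterogeneous hydrogenolysis of the four benzyl ethers at ambient pressure. The aryl sulfate salt, the chelated C4 ketone, the benzylic O1–C2 bond and the flavone double bond should survive if the reaction is stopped at complete debenzylation, and brief cold acidification converts the sodium salt into the hydrogen sulfate.

## Compound list

1 | apigenin | O=c1cc(-c2ccc(O)cc2)oc2cc(O)cc(O)c12 | starting material
2 | 5-hydroxy-2-(4-hydroxyphenyl)-7-(methoxymethoxy)-4H-chromen-4-one | O=c1cc(-c2ccc(O)cc2)oc2cc(OCOC)cc(O)c12 | intermediate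
3 | 5-(benzyloxy)-2-[4-(benzyloxy)phenyl]-7-(methoxymethoxy)-4H-chromen-4-one | O=c1cc(-c2ccc(OCc3ccccc3)cc2)oc2cc(OCOC)cc(OCc3ccccc3)c12 | intermediate
4 | 5-(benzyloxy)-2-[4-(benzyloxy)phenyl]-8-iodo-7-(methoxymethoxy)-4H-chromen-4-one | O=c1cc(-c2ccc(OCc3ccccc3)cc2)oc2c(I)c(OCOC)cc(OCc3ccccc3)c12 | intermediate
5 | 5-(benzyloxy)-2-[4-(benzyloxy)phenyl]-7-hydroxy-8-iodo-4H-chromen-4-one | O=c1cc(-c2ccc(OCc3ccccc3)cc2)oc2c(I)c(O)cc(OCc3ccccc3)c12 | intermediate
6 | 5-(benzyloxy)-2-[4-(benzyloxy)phenyl]-8-iodo-4-oxo-4H-chromen-7-yl neopentyl sulfate | O=c1cc(-c2ccc(OCc3ccccc3)cc2)oc2c(I)c(OS(=O)(=O)OCC(C)(C)C)cc(OCc3ccccc3)c12 | intermediate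
7 | 1-(2,4,6-trihydroxyphenyl)ethan-1-one | CC(=O)c1c(O)cc(O)cc1O | starting material
8 | 1-[2,4-bis(benzyloxy)-6-hydroxyphenyl]ethan-1-one | CC(=O)c1c(O)cc(OCc2ccccc2)cc1OCc1ccccc1 | intermediate
9 | 1-[2,4-bis(benzyloxy)-6-(methoxymethoxy)phenyl]ethan-1-one | CC(=O)c1c(OCOC)cc(OCc2ccccc2)cc1OCc1ccccc1 | intermediate
10 | 1-[2,4-bis(benzyloxy)-6-(methoxymethoxy)phenyl]-2-Fl-ethan-1-one | O=C(Cc1c(OS(=O)(=O)OCC(C)(C)C)cc(OCc2ccccc2)c2c(=O)cc(-c3ccc(OCc4ccccc4)cc3)oc12)c1c(OCOC)cc(OCc2ccccc2)cc1OCc1ccccc1 | intermediate
11 | 4-hydroxybenzaldehyde | O=Cc1ccc(O)cc1 | starting material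
12 | 4-(methoxymethoxy)benzaldehyde | COCOc1ccc(C=O)cc1 | intermediate
13 | (E)-1-[2,4-bis(benzyloxy)-6-(methoxymethoxy)phenyl]-2-Fl-3-[4-(methoxymethoxy)phenyl]prop-2-en-1-one | O=C(c1c(OCOC)cc(OCc2ccccc2)cc1OCc1ccccc1)/C(=C/c1ccc(OCOC)cc1)c1c(OS(=O)(=O)OCC(C)(C)C)cc(OCc2ccccc2)c2c(=O)cc(-c3ccc(OCc4ccccc4)cc3)oc12 | intermediate
14 | (R)-1-[2,4-bis(benzyloxy)-6-(methoxymethoxy)phenyl]-2-Fl-3-[4-(methoxymethoxy)phenyl]propan-1-one | O=C(c1c(OCOC)cc(OCc2ccccc2)cc1OCc1ccccc1)[C@H](Cc1ccc(OCOC)cc1)c1c(OS(=O)(=O)OCC(C)(C)C)cc(OCc2ccccc2)c2c(=O)cc(-c3ccc(OCc4ccccc4)cc3)oc12 | intermediate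
15 | (R)-1-[2,4-bis(benzyloxy)-6-hydroxyphenyl]-2-Fl-3-(4-hydroxyphenyl)propan-1-one | O=C(c1c(O)cc(OCc2ccccc2)cc1OCc1ccccc1)[C@H](Cc1ccc(O)cc1)c1c(OS(=O)(=O)OCC(C)(C)C)cc(OCc2ccccc2)c2c(=O)cc(-c3ccc(OCc4ccccc4)cc3)oc12 | intermediate
16 | (R)-1-[2,4-bis(benzyloxy)-6-hydroxyphenyl]-2-Fl-3-(4-oxocyclohexa-2,5-dien-1-ylidene)propan-1-one (para-quinone methide) | O=C(c1c(O)cc(OCc2ccccc2)cc1OCc1ccccc1)[C@H](C=C1C=CC(=O)C=C1)c1c(OS(=O)(=O)OCC(C)(C)C)cc(OCc2ccccc2)c2c(=O)cc(-c3ccc(OCc4ccccc4)cc3)oc12 | intermediate
17 | (2R,3S)-5,7-bis(benzyloxy)-2-(4-hydroxyphenyl)-3-Fl-chroman-4-one | O=C1c2c(OCc3ccccc3)cc(OCc3ccccc3)cc2O[C@@H](c2ccc(O)cc2)[C@@H]1c1c(OS(=O)(=O)OCC(C)(C)C)cc(OCc2ccccc2)c2c(=O)cc(-c3ccc(OCc4ccccc4)cc3)oc12 | intermediate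
18 | sodium 5-(benzyloxy)-2-[4-(benzyloxy)phenyl]-8-[(2R,3S)-5,7-bis(benzyloxy)-2-(4-hydroxyphenyl)-4-oxochroman-3-yl]-4-oxo-4H-chromen-7-yl sulfate | O=C1c2c(OCc3ccccc3)cc(OCc3ccccc3)cc2O[C@@H](c2ccc(O)cc2)[C@@H]1c1c(OS(=O)(=O)[O-])cc(OCc2ccccc2)c2c(=O)cc(-c3ccc(OCc4ccccc4)cc3)oc12.[Na+] | intermediate
19 | sodium 8-[(2R,3S)-5,7-dihydroxy-2-(4-hydroxyphenyl)-4-oxochroman-3-yl]-5-hydroxy-2-(4-hydroxyphenyl)-4-oxo-4H-chromen-7-yl sulfate | O=C1c2c(O)cc(O)cc2O[C@@H](c2ccc(O)cc2)[C@@H]1c1c(OS(=O)(=O)[O-])cc(O)c2c(=O)cc(-c3ccc(O)cc3)oc12.[Na+] | intermediate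
20 | (2R,3S)-5,7-dihydroxy-2-(4-hydroxyphenyl)-3-[5-hydroxy-2-(4-hydroxyphenyl)-4-oxo-7-(sulfooxy)-4H-chromen-8-yl]chroman-4-one (CNP0271389.1) | O=C1c2c(O)cc(O)cc2O[C@@H](c2ccc(O)cc2)[C@@H]1c1c(OS(=O)(=O)O)cc(O)c2c(=O)cc(-c3ccc(O)cc3)oc12 | target

## Step count and least certain steps

Total: 15 steps. Longest linear sequence: 12 steps (from 1 through steps 1–5, 8 and 10–15).

**Step 13 (key step).** The most likely failure is tautomerisation of the quinone methide to the achiral α-aryl chalcone before the ring A hydroxyl captures it, which would erase the C3 information. Oxidation at the wrong phenol or further oxidation of the product is the second risk. The C3 proton of 16 is acidic (α to the ketone, benzylic, vinylogous to the quinone methide carbonyl), so this pathway is intrinsically available. Fallback, from 13 back to 17: both acetals of 13 are removed with dilute HCl in MeOH/THF to give the (E)-chalcone diol F1. F1 is cyclised with NaOAc in EtOH at 60 °C (oxa-Michael addition, equilibrating to the trans isomer) to the racemic trans-flavanone, that is 17 together with its (2S,3R)-enantiomer F2. The two are separated by preparative chromatography on a chiral stationary phase. F2 can be returned to the racemate under the same basic conditions, which reopen it to F1.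

**Step 11.** The likely failures are lack of turnover at the enone, which is flanked by two ortho-disubstituted aryl groups, or poor facial discrimination; alkene isomerisation before reduction would also lower the selectivity. Fallback, from 13 back to 14: conjugate reduction with catalytic [CuH(PPh3)]6 and PhSiH3 in toluene, with NH4F work-up, should deliver hydride to the less hindered C2 and give the racemic ketone, that is 14 together with its (S)-enantiomer F3. Preparative chiral SFC provides 14. F3 is racemised with catalytic DBU and recycled.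

**Step 10.** The likely failure is an unfavourable aldol equilibrium and slow dehydration at the crowded methylene; prolonged heating with the amine salt could also start to dealkylate the sulfate diester. Fallback, from 10 back to 13: the lithium enolate of 10 (LiN(SiMe3)2, THF, −78 °C) is added to 12 to give the aldol adduct F4 as a mixture of diastereomers. F4 is converted with MsCl and Et3N in CH2Cl2 at −20 °C into the mesylate F5. DBU at rt then eliminates by E1cB to 13.

**Step 8.** The likely failure is slow coupling at the di-ortho-substituted C8''–I bond, with protodeiodination taking over. Fallback, from 6 back to 10, forming the aryl–acyl bond instead: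
- Reformatsky–Negishi coupling of 6 with BrZnCH2CO2tBu (Pd2(dba)3, XPhos, THF, 50 °C) gives the tert-butyl ester F6.
- TFA in CH2Cl2 at 0 °C gives the acid F7.
- Friedel–Crafts acylation of commercial 3,5-bis(benzyloxy)phenol with F7 and (CF3CO)2O in CH2Cl2 (0 °C to rt), directed ortho to the hydroxyl, gives the hydroxy ketone F8.
- MOMCl and iPr2NEt in CH2Cl2 convert F8 into 10.

**Step 14.** The likely failures are incomplete dealkylation at the hindered neopentyl carbon, or ring opening and epimerisation of the 4'-hydroxyflavanone during prolonged heating with the salt. Fallback, from 17 back to 19: the benzyl ethers are hydrogenolysed first (H2, Pd/C, THF/MeOH) to give the hexahydroxy neopentyl sulfate F9, whose chelated 5-hydroxy-4-ketone is less prone to enolisation. F9 is then dealkylated with NaN3 in DMSO at 50 °C to 19, which is acidified as in step 15 to 20.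

## Further compounds

F1 | step 13 | (E)-1-[2,4-bis(benzyloxy)-6-hydroxyphenyl]-2-Fl-3-(4-hydroxyphenyl)prop-2-en-1-one | O=C(c1c(O)cc(OCc2ccccc2)cc1OCc1ccccc1)/C(=C/c1ccc(O)cc1)c1c(OS(=O)(=O)OCC(C)(C)C)cc(OCc2ccccc2)c2c(=O)cc(-c3ccc(OCc4ccccc4)cc3)oc12
F2 | step 13 | (2S,3R)-5,7-bis(benzyloxy)-2-(4-hydroxyphenyl)-3-Fl-chroman-4-one (enantiomer of 17) | O=C1c2c(OCc3ccccc3)cc(OCc3ccccc3)cc2O[C@H](c2ccc(O)cc2)[C@H]1c1c(OS(=O)(=O)OCC(C)(C)C)cc(OCc2ccccc2)c2c(=O)cc(-c3ccc(OCc4ccccc4)cc3)oc12
F3 | step 11 | (S)-1-[2,4-bis(benzyloxy)-6-(methoxymethoxy)phenyl]-2-Fl-3-[4-(methoxymethoxy)phenyl]propan-1-one (enantiomer of 14) | O=C(c1c(OCOC)cc(OCc2ccccc2)cc1OCc1ccccc1)[C@@H](Cc1ccc(OCOC)cc1)c1c(OS(=O)(=O)OCC(C)(C)C)cc(OCc2ccccc2)c2c(=O)cc(-c3ccc(OCc4ccccc4)cc3)oc12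
F4 | step 10 | 1-[2,4-bis(benzyloxy)-6-(methoxymethoxy)phenyl]-2-Fl-3-hydroxy-3-[4-(methoxymethoxy)phenyl]propan-1-one (mixture of diastereomers) | O=C(c1c(OCOC)cc(OCc2ccccc2)cc1OCc1ccccc1)C(C(O)c1ccc(OCOC)cc1)c1c(OS(=O)(=O)OCC(C)(C)C)cc(OCc2ccccc2)c2c(=O)cc(-c3ccc(OCc4ccccc4)cc3)oc12
F5 | step 10 | 3-[2,4-bis(benzyloxy)-6-(methoxymethoxy)phenyl]-2-Fl-1-[4-(methoxymethoxy)phenyl]-3-oxopropyl methanesulfonate (mixture of diastereomers) | O=C(c1c(OCOC)cc(OCc2ccccc2)cc1OCc1ccccc1)C(C(OS(C)(=O)=O)c1ccc(OCOC)cc1)c1c(OS(=O)(=O)OCC(C)(C)C)cc(OCc2ccccc2)c2c(=O)cc(-c3ccc(OCc4ccccc4)cc3)oc12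
F6 | step 8 | tert-butyl 2-Fl-acetate | CC(C)(C)OC(=O)Cc1c(OS(=O)(=O)OCC(C)(C)C)cc(OCc2ccccc2)c2c(=O)cc(-c3ccc(OCc4ccccc4)cc3)oc12
F7 | step 8 | 2-Fl-acetic acid | OC(=O)Cc1c(OS(=O)(=O)OCC(C)(C)C)cc(OCc2ccccc2)c2c(=O)cc(-c3ccc(OCc4ccccc4)cc3)oc12
F8 | step 8 | 1-[2,4-bis(benzyloxy)-6-hydroxyphenyl]-2-Fl-ethan-1-one | O=C(Cc1c(OS(=O)(=O)OCC(C)(C)C)cc(OCc2ccccc2)c2c(=O)cc(-c3ccc(OCc4ccccc4)cc3)oc12)c1c(O)cc(OCc2ccccc2)cc1OCc1ccccc1
F9 | step 14 | 8-[(2R,3S)-5,7-dihydroxy-2-(4-hydroxyphenyl)-4-oxochroman-3-yl]-5-hydroxy-2-(4-hydroxyphenyl)-4-oxo-4H-chromen-7-yl neopentyl sulfate | O=C1c2c(O)cc(O)cc2O[C@@H](c2ccc(O)cc2)[C@@H]1c1c(OS(=O)(=O)OCC(C)(C)C)cc(O)c2c(=O)cc(-c3ccc(O)cc3)oc12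
A1 | alternative 1 | 2,3-trans-flavan 4-O-TBS ether carrying at C3 a 4-benzyloxy-2-hydroxy-6-(triisopropylsilyloxy)phenyl group | CC(C)(C)[Si](C)(C)O[C@H]1c2c(OCc3ccccc3)cc(OCc3ccccc3)cc2O[C@@H](c2ccc(OCc3ccccc3)cc2)[C@@H]1c1c(O[Si](C(C)C)(C(C)C)C(C)C)cc(OCc2ccccc2)cc1O
A2 | alternative 1 | 2,3-trans-flavan 4-O-TBS ether carrying at C3 a (triisopropylsilyloxy)ethynyl group | CC(C)(C)[Si](C)(C)O[C@H]1c2c(OCc3ccccc3)cc(OCc3ccccc3)cc2O[C@@H](c2ccc(OCc3ccccc3)cc2)[C@@H]1C#CO[Si](C(C)C)(C(C)C)C(C)C
A3 | alternative 1 | 3-(benzyloxy)cyclobut-2-en-1-one | O=C1CC(OCc2ccccc2)=C1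
A4 | alternative 2 | (2R,3S)-pentabenzyl ether of the desulfated target with free 7''-hydroxyl | O=C1c2c(OCc3ccccc3)cc(OCc3ccccc3)cc2O[C@@H](c2ccc(OCc3ccccc3)cc2)[C@@H]1c1c(O)cc(OCc2ccccc2)c2c(=O)cc(-c3ccc(OCc4ccccc4)cc3)oc12
A5 | alternative 2 | (2R,3S)-5,7-bis(benzyloxy)-2-[4-(benzyloxy)phenyl]-3-[4-(benzyloxy)-2,6-dihydroxy-3-iodophenyl]chroman-4-one | O=C1c2c(OCc3ccccc3)cc(OCc3ccccc3)cc2O[C@@H](c2ccc(OCc3ccccc3)cc2)[C@@H]1c1c(O)cc(OCc2ccccc2)c(I)c1O
A6 | alternative 2 | 1-(benzyloxy)-4-ethynylbenzene | C#Cc1ccc(OCc2ccccc2)cc1
A7 | alternative 3 | 2,3-trans-4-methoxyflavan carrying the protected flavone at C3 (drawn 3,4-trans) | CO[C@H]1c2c(OCc3ccccc3)cc(OCc3ccccc3)cc2O[C@@H](c2ccc(OCc3ccccc3)cc2)[C@@H]1c1c(OCOC)cc(OCc2ccccc2)c2c(=O)cc(-c3ccc(OCc4ccccc4)cc3)oc12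
A8 | alternative 3 | 2,4-bis(benzyloxy)-6-hydroxybenzaldehyde | O=Cc1c(O)cc(OCc2ccccc2)cc1OCc1ccccc1
A9 | alternative 3 | (E)-5-(benzyloxy)-2-[4-(benzyloxy)phenyl]-8-[4-(benzyloxy)styryl]-7-(methoxymethoxy)-4H-chromen-4-one | O(Cc1ccccc1)c1ccc(/C=C/c2c(OCOC)cc(OCc3ccccc3)c3c(=O)cc(-c4ccc(OCc5ccccc5)cc4)oc23)cc1
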